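**Plan**

1. Atom labels follow the target SMILES (C1–C30). Ring A is C6/C7/C8/C12/C14/C15, lactone ring B is C15/O16/C17/C19/C27, ring C is C19/C21/C23/C25/C26/C27, and the eleven-membered ring runs through C2–C6, C15, C27, C26, C25, C28, C30. The enabling feature is that O16 sits on tertiary C15, which is γ to carboxyl carbon C17 and cis to it across C19–C27 of ring C, so O16–C15 can be made last from C15–H.
2. Retrosynthesis cuts O16–C15 (C–H lactonisation), takes the C21/C23 oxygens back to one acetate, then cuts C3–C4 (ring-closing metathesis), C19–C20 (methylation) and C15–C27 (decarboxylative radical conjugate addition). Ring A is then opened by a Diels–Alder disconnection (C6–C15, C12–C14) and ring C by a Michael/aldol disconnection (C23–C25, C19–C27).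
3. Forward, ring C is built on the chain aldehyde from the meso anhydride and ring A is made separately. The two are joined at C15–C27, the macrocycle is closed, ring B is formed, and the oxidation level is adjusted to the dione acid.
4. C2/C28 come from desymmetrisation of the meso anhydride, C25 from the prolinol catalyst, and C6/C12 from the Evans Diels–Alder reaction. C15 comes from radical attack anti to the C6 and C12 substituents, C27 from hydride addition anti to the C25 branch, and C19 from methylation anti to the axial C15 branch inside the macrocycle. The lactonisation retains C15.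

Key step: step 24

Assumption: the alkaloid-catalysed methanolysis of step 1 is taken to give the (2R,4S) hemiester with (DHQD)2AQN; if the sense is the reverse, the pseudoenantiomer (DHQ)2AQN is used and nothing else changes.

**Route**

Step 1
Reactants: 1 cis-2,4-dimethylglutaric anhydride
Product: 2 (2R,4S)-5-methoxy-2,4-dimethyl-5-oxopentanoic acid
Conditions: MeOH (10 equiv), (DHQD)2AQN (10 mol%), Et2O, −30 °C
Reagents that add atoms: methanol, CO
Why: Cinchona alkaloid-catalysed desymmetrising methanolysis of the meso anhydride opens one enantiotopic carbonyl, which fixes the syn pair C2/C28 in the absolute sense without touching either centre.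

Step 2
Reactants: 2 hemiester
Product: 3 methyl (2S,4R)-5-hydroxy-2,4-dimethylpentanoate
Conditions: BH3·SMe2, THF, 0 °C to rt; MeOH quench
Reagents that add atoms: none
Why: Borane reduces the carboxylic acid far faster than the ester (chemoselective acid reduction through the acyloxyborane) and forms no enolisable intermediate; any δ-lactone formed on standing converges in step 3.

Step 3
Reactants: 3 hydroxy ester
Product: 4 (3S,5R)-3,5-dimethyloxan-2-ol
Conditions: iBu2AlH (2.2 equiv), CH2Cl2, −78 °C; Rochelle salt
Reagents that add atoms: none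
Why: Partial reduction of the ester with iBu2AlH stops at the aldehyde level because the tetrahedral aluminium acetal survives at −78 °C and gives the six-membered lactol on work-up.

Step 4
Reactants: 4 lactol
Product: 5 (2R,4S)-2,4-dimethylhex-5-en-1-ol
Conditions: Ph3PCH3Br, KOtBu, THF, 0 °C to rt
Reagents that add atoms: methylenetriphenylphosphorane, C=P(c1ccccc1)(c1ccccc1)c1ccccc1
Why: Wittig methylenation of the open hydroxy aldehyde form of the lactol gives the terminal alkene at C3 under conditions that should not enolise the α-methyl centre.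

Step 5
Reactants: 5 alkenol
Product: 7 (2E,4R,6S)-4,6-dimethylocta-2,7-dienal, via aldehyde 6 (not isolated)
Conditions: Dess–Martin periodinane, CH2Cl2, 0 °C to rt; filter, then Ph3P=CHCHO, toluene, 80 °C
Reagents that add atoms: (triphenylphosphoranylidene)acetaldehyde, O=CC=P(c1ccccc1)(c1ccccc1)c1ccccc1
Why: Dess–Martin oxidation followed by Wittig reaction of the volatile α-branched aldehyde with the stabilised formyl ylide should give the E-enal (C27–C26=C25) without base, so C28 is not epimerised.

Step 6
Reactants: 7 enal, 8 tert-butyl 3-oxobutanoate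
Product: 11 (5S)-5-[(2R,4S)-4-methylhex-5-en-2-yl]cyclohex-2-en-1-one, via Michael adduct 9 (not isolated), via cyclohexenone ester 10 (not isolated)
Conditions: (R)-2-{bis[3,5-bis(trifluoromethyl)phenyl][(trimethylsilyl)oxy]methyl}pyrrolidine (10 mol%), PhCO2H (10 mol%), toluene, rt; then TsOH·H2O (20 mol%), 80 °C
Reagents that add atoms: none
Why: Iminium-catalysed Michael addition of the keto ester to the enal (the silyl prolinol ether shields one face of the E-iminium ion, so the catalyst and not C28 sets C25, and the iminium path outruns dienamine formation), then acid-promoted intramolecular aldol condensation with loss of isobutene and CO2, gives ring C (organocatalytic Robinson-type annulation).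

Step 7
Reactants: 11 ring C enone
Product: 12 (5S)-2-iodo-5-[(2R,4S)-4-methylhex-5-en-2-yl]cyclohex-2-en-1-one
Conditions: I2, pyridine, CH2Cl2, 0 °C to rt
Reagents that add atoms: iodine, [I][I]
Why: α-Iodination of the enone by conjugate addition of pyridine, iodination of the enolate and elimination (Johnson α-iodoenone synthesis) touches neither the isolated vinyl group nor C25.

Step 8
Reactants: 12 iodoenone
Product: 13 2-(trimethylsilyl)ethyl (4S)-4-[(2R,4S)-4-methylhex-5-en-2-yl]-6-oxocyclohex-1-ene-1-carboxylate
Conditions: CO (1 atm), Pd(OAc)2 (5 mol%), PPh3 (10 mol%), Me3SiCH2CH2OH (3 equiv), iPr2NEt, DMF, 50 °C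
Reagents that add atoms: carbon monoxide, [C-]#[O+]; 2-(trimethylsilyl)ethanol, C[Si](C)(C)CCO
Why: Palladium-catalysed alkoxycarbonylation of the α-iodoenone (oxidative addition to zerovalent palladium, CO insertion, alcoholysis) installs C17 as an ester that fluoride can later remove beside a tert-butyl ester.

Step 9
Reactants: 14 pent-1-en-4-yne
Product: 16 (E)-1-iodopenta-1,4-diene, via alkenylzirconocene 15 (not isolated)
Conditions: Cp2Zr(H)Cl, THF, rt; then I2, 0 °C
Reagents that add atoms: iodine, [I][I]
Why: Hydrozirconation adds Zr–H syn and terminally to the alkyne in preference to the alkene, and iodinolysis of the C–Zr bond with retention gives the E-iodide.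

Step 10
Reactants: 17 tert-butyl but-2-ynoate
Product: 18 tert-butyl (E)-2-(tributylstannyl)but-2-enoate
Conditions: Bu3SnH, Pd(PPh3)4 (2 mol%), THF, 0 °C
Reagents that add atoms: tributyltin hydride, CCCC[SnH](CCCC)CCCC
Why: Palladium-catalysed hydrostannation of the alkynoate is syn and places tin on the α-carbon, so the methyl group ends cis to the ester.

Step 11
Reactants: 18 stannane, 16 iodide
Product: 19 tert-butyl (2Z,3E)-2-ethylidenehepta-3,6-dienoate
Conditions: Pd(PPh3)4 (5 mol%), CuCl, LiCl, DMSO, 50 °C
Reagents that add atoms: none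
Why: Stille coupling with copper-assisted transmetalation of the hindered α-stannyl enoate joins C8 to C7 with retention of both alkene geometries, giving the diene C12=C8–C7=C6 with both terminal substituents outside.

Step 12
Reactants: 20 (S)-4-benzyl-1,3-oxazolidin-2-one, 21 acryloyl chloride
Product: 22 (S)-3-acryloyl-4-benzyl-1,3-oxazolidin-2-one
Conditions: n-BuLi, THF, −78 °C; then 21, −78 to 0 °C
Reagents that add atoms: none
Why: N-Acylation of the lithiated oxazolidinone with the acid chloride at low temperature should give the acrylimide before it can polymerise.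

Step 13
Reactants: 19 diene, 22 acrylimide
Product: 23 Diels–Alder imide (ring A with C6 allyl, C12 methyl and C15 acyl all cis)
Conditions: Et2AlCl (1.4 equiv), CH2Cl2, −78 to −20 °C
Reagents that add atoms: none
Why: In this Evans auxiliary-controlled Diels–Alder reaction the aluminium-chelated s-cis acrylimide is attacked on the face away from the benzyl group through the endo transition state, with acyl-bearing C15 bonding to C6 (para to the C8 ester, as in the dimerisation of 2-alkoxycarbonyl butadienes); this sets C6 and C12 in the absolute sense, and the (Z,E)-diene geometry puts C5 and C13 cis.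

Step 14
Reactants: 23 Diels–Alder imide
Product: 24 (1R,2S,5S)-4-(tert-butoxycarbonyl)-5-methyl-2-(prop-2-en-1-yl)cyclohex-3-ene-1-carboxylic acid
Conditions: LiOH, H2O2, THF–H2O, 0 °C; Na2SO3; HCl to pH 3
Reagents that add atoms: hydrogen peroxide, OO
Why: Hydroperoxide attacks the exocyclic imide carbonyl selectively (standard auxiliary removal, with 20 recovered), and the tert-butyl enoate is inert at 0 °C.

Step 15
Reactants: 24 ring A acid, 13 ring C enone ester
Product: 26 coupled keto ester (C15–C27 bond; C27 trans to the C25 branch), via redox-active ester 25 (not isolated)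
Conditions: N-hydroxyphthalimide, DIC, DMAP (cat.), CH2Cl2, rt; then 13 (1.5 equiv), Ru(bpy)3(PF6)2 (1 mol%), Hantzsch ester (1.5 equiv), iPr2NEt·HBF4, CH2Cl2, blue LEDs, rt
Reagents that add atoms: none
Why: Photoreductive fragmentation of the N-acyloxyphthalimide gives the secondary C15 radical, which adds to C27 of the doubly activated enone (decarboxylative Giese reaction) from the ring A face opposite the C6 allyl and the pseudoaxial C12 methyl, so C15–H ends cis to C5 as in the target; the C27 centre formed here is erased in step 16.

Step 16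
Reactants: 26 coupled keto ester
Product: 28 alkylidene β-keto ester (C27=C19), via selanyl keto ester 27 (not isolated)
Conditions: PhSeCl, pyridine, CH2Cl2, 0 °C; then H2O2 (30%), 0 °C to rt
Reagents that add atoms: none
Why: Selenenylation of the β-keto ester at C19 and syn elimination of the selenoxide toward its only β-hydrogen, C27–H (Reich–Sharpless dehydrogenation), returns C27 to sp2; C15, now γ to the keto ester, already sits in its more stable configuration trans to the C6 allyl group.

Step 17
Reactants: 28 alkylidene β-keto ester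
Product: 29 cis keto ester (C15 and C28 branches cis on ring C)
Conditions: Cu(OAc)2 (5 mol%), 1,2-bis(diphenylphosphino)benzene (5 mol%), (EtO)2MeSiH (1.5 equiv), tBuOH (1.5 equiv), toluene, rt
Reagents that add atoms: none
Why: Ligated copper hydride reduces the doubly activated alkene in the conjugate sense and leaves the terminal alkenes and the singly activated ring A enoate alone; hydride adds axially to C27 anti to the C25 branch (the sense shown by nucleophiles with 5-substituted cyclohexenones), so ring A and the C25 branch become cis.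

Step 18
Reactants: 29 cis keto ester
Product: 30 macrocyclic keto ester (C3=C4)
Conditions: second-generation Grubbs catalyst (10 mol%), CH2Cl2 (1 mM), 40 °C
Reagents that add atoms: none
Why: Ring-closing metathesis of the C6 allyl group with the C2 vinyl group closes the eleven-membered ring because the cis-1,3 branches on ring C and the trans-vicinal C5/C27 on ring A point the chain ends toward each other, while the trisubstituted enoate is inert; the alkene geometry is irrelevant.

Step 19
Reactants: 30 macrocyclic keto ester
Product: 31 saturated macrocyclic keto ester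
Conditions: H2 (1 atm), RhCl(PPh3)3 (10 mol%), benzene–EtOH, rt
Reagents that add atoms: none
Why: Homogeneous hydrogenation with RhCl(PPh3)3 saturates the disubstituted C3=C4 alkene and spares the hindered, conjugated C7=C8 alkene and the ketone.

Step 20
Reactants: 31 saturated macrocyclic keto ester
Product: 32 C19-methyl keto ester
Conditions: Cs2CO3, MeI, DMF, 0 °C to rt
Reagents that add atoms: iodomethane, CI
Why: C-Alkylation of the β-keto ester enolate creates quaternary C19; the ansa bridge holds the C15 and C28 branches axial on ring C, so MeI enters C19 axially from the opposite face and C20 ends trans to C15 with C17 cis to it.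

Step 21
Reactants: 32 C19-methyl keto ester
Product: 33 C21 alcohol
Conditions: NaBH4, MeOH–THF, −20 °C
Reagents that add atoms: none
Why: Borohydride reduces only the ketone, from the face away from the bridge (axial approach is blocked by both axial branches), giving the C21 alcohol cis to C17; this centre is removed again in step 26.

Step 22
Reactants: 33 C21 alcohol
Product: 34 C21 acetate
Conditions: Ac2O, DMAP, pyridine, CH2Cl2, rt
Reagents that add atoms: acetic anhydride, CC(=O)OC(C)=O
Why: DMAP-catalysed acetylation keeps C21 at the alcohol level, because a C21 ketone would make the free acid a β-keto acid, and the acetate withdraws electron density from C21–H and C23–H ahead of the oxidation.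

Step 23
Reactants: 34 C21 acetate
Product: 35 seco acid (C15–H, free C17 acid)
Conditions: Bu4NF, THF, 0 °C to rt; dilute HCl work-up
Reagents that add atoms: none
Why: Fluoride attacks silicon and the 2-(trimethylsilyl)ethyl ester fragments to carboxylate, ethylene and Me3SiF (β-elimination), which should leave the tert-butyl ester and the hindered acetate in place.

Step 24
Reactants: 35 seco acid
Product: 37 spiro lactone acetate, via hydroxy acid 36 (not isolated)
Conditions: [Fe((S,S)-PDP)(MeCN)2](SbF6)2 (3 × 5 mol%; PDP = 1,1′-bis(pyridin-2-ylmethyl)-2,2′-bipyrrolidine), H2O2 (50% aq., 3 × 1.2 equiv, slow addition), MeCN, rt, no acid additive; recovered 35 recycled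
Reagents that add atoms: hydrogen peroxide, OO
Why: The carboxylate of 35 takes the place of the usual carboxylic acid additive on iron, so O–O heterolysis gives a carboxylate-bound electrophilic oxoiron species (formally pentavalent iron) that abstracts the C15 hydrogen through a seven-membered transition state and returns hydroxyl to the short-lived C15 radical before it can invert, giving γ-hydroxy acid 36. Ring B then closes by 5-exo-trig attack of O16 on acyl carbon C17 with loss of water, as expected for a tertiary alcohol held cis to the carboxyl. The closest known reaction type is the carboxylic acid-directed γ-lactonisation of tertiary C–H bonds with Fe(PDP)- and Mn(PDP)-type catalysts and H2O2. The only new stereocentre, spiro C15, forms with retention and is therefore controlled by the C15–H configuration set in step 15, while the cis relation of C17 and C15 on ring C (steps 17 and 20) allows only the cis-fused lactone. The step needs site selectivity over the other tertiary C–H bonds (C2, C28, C25, C27, allylic C6 and C12) and the secondary γ-positions C23 and C26, and chemoselectivity over the C7=C8 alkene. These should be secured by delivery from the bound carboxylate to the one tertiary γ-hydrogen, by the ansa bridge (which fixes the C15–C27 rotamer with C15–H pointing at the equatorial carboxyl and keeps that carboxyl away from the ring hydrogens on C23 and C26), by the acetate (which deactivates C21–H and C23–H), and by the electron-poor, trisubstituted, flanked enoate.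

Step 25
Reactants: 37 spiro lactone acetate
Product: 38 hydroxy lactone
Conditions: K2CO3, MeOH, rt
Reagents that add atoms: none
Why: Methanolysis removes the acetate; should methoxide open the γ-lactone, the tertiary C15 alkoxide re-closes it in the same medium, and C19 carries no hydrogen to epimerise.

Step 26
Reactants: 38 hydroxy lactone
Product: 39 keto lactone (C21 ketone)
Conditions: Dess–Martin periodinane, CH2Cl2, rt
Reagents that add atoms: none
Why: Dess–Martin oxidation of the hindered secondary alcohol gives a β-keto lactone on quaternary C19, which can neither decarboxylate nor enolise toward C19.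

Step 27
Reactants: 39 keto lactone
Product: 40 dione tert-butyl ester
Conditions: SeO2, 1,4-dioxane–H2O, 90 °C
Reagents that add atoms: selenium dioxide, O=[Se]=O
Why: In this Riley oxidation the C21 ketone can enolise only toward C23, so SeO2 converts that methylene to the second carbonyl; C25 should keep its configuration because the cis-1,3-bridged ring C cannot hold the epimer.

Step 28
Reactants: 40 dione tert-butyl ester
Product: 41 CNP0115928.1
Conditions: CF3CO2H, CH2Cl2, 0 °C to rt
Reagents that add atoms: none
Why: Acidolysis of the tert-butyl ester through the tert-butyl cation frees the C9 acid without base, which the 1,2-dione (benzilic acid rearrangement, C25 enolisation) would not tolerate.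

**Compound list**

1 | cis-2,4-dimethylglutaric anhydride (meso; (3R,5S)-3,5-dimethyloxane-2,6-dione) | C[C@H]1C[C@@H](C)C(=O)OC1=O | starting material
2 | (2R,4S)-5-methoxy-2,4-dimethyl-5-oxopentanoic acid (acid carbon becomes C25, ester carbon becomes C3) | OC(=O)[C@H](C)C[C@H](C)C(=O)OC | intermediate
3 | methyl (2S,4R)-5-hydroxy-2,4-dimethylpentanoate | OC[C@H](C)C[C@H](C)C(=O)OC | intermediate
4 | (3S,5R)-3,5-dimethyloxan-2-ol (lactol, both anomers) | OC1OC[C@H](C)C[C@@H]1C | intermediate
5 | (2R,4S)-2,4-dimethylhex-5-en-1-ol | C=C[C@@H](C)C[C@@H](C)CO | intermediate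
6 | (2R,4S)-2,4-dimethylhex-5-enal (not isolated) | C=C[C@@H](C)C[C@@H](C)C=O | intermediate
7 | (2E,4R,6S)-4,6-dimethylocta-2,7-dienal | C=C[C@@H](C)C[C@@H](C)/C=C/C=O | intermediate
8 | tert-butyl 3-oxobutanoate | CC(=O)CC(=O)OC(C)(C)C | starting material
9 | tert-butyl (3R,4R,6S)-2-acetyl-4,6-dimethyl-3-(2-oxoethyl)oct-7-enoate (Michael adduct, C2 epimers; not isolated) | C=C[C@@H](C)C[C@@H](C)[C@@H](CC=O)C(C(C)=O)C(=O)OC(C)(C)C | intermediate
10 | tert-butyl (6R)-6-[(2R,4S)-4-methylhex-5-en-2-yl]-2-oxocyclohex-3-ene-1-carboxylate (C1 epimers; not isolated) | C=C[C@@H](C)C[C@@H](C)[C@H]1CC=CC(=O)C1C(=O)OC(C)(C)C | intermediate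
11 | (5S)-5-[(2R,4S)-4-methylhex-5-en-2-yl]cyclohex-2-en-1-one (ring C; ring position 5 is C25) | C=C[C@@H](C)C[C@@H](C)[C@@H]1CC(=O)C=CC1 | intermediate
12 | (5S)-2-iodo-5-[(2R,4S)-4-methylhex-5-en-2-yl]cyclohex-2-en-1-one | C=C[C@@H](C)C[C@@H](C)[C@@H]1CC(=O)C(I)=CC1 | intermediate
13 | 2-(trimethylsilyl)ethyl (4S)-4-[(2R,4S)-4-methylhex-5-en-2-yl]-6-oxocyclohex-1-ene-1-carboxylate | C=C[C@@H](C)C[C@@H](C)[C@@H]1CC(=O)C(C(=O)OCC[Si](C)(C)C)=CC1 | intermediate
14 | pent-1-en-4-yne | C=CCC#C | starting material
15 | chlorobis(cyclopentadienyl)[(1E)-penta-1,4-dien-1-yl]zirconium (not isolated) | C=CC/C=C/[Zr](Cl)(C1C=CC=C1)C1C=CC=C1 | intermediate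
16 | (E)-1-iodopenta-1,4-diene | I/C=C/CC=C | intermediate
17 | tert-butyl but-2-ynoate | CC#CC(=O)OC(C)(C)C | starting material
18 | tert-butyl (E)-2-(tributylstannyl)but-2-enoate | C/C=C(/[Sn](CCCC)(CCCC)CCCC)C(=O)OC(C)(C)C | intermediate
19 | tert-butyl (2Z,3E)-2-ethylidenehepta-3,6-dienoate | C/C=C(/C=C/CC=C)C(=O)OC(C)(C)C | intermediate
20 | (S)-4-benzyl-1,3-oxazolidin-2-one | O=C1N[C@@H](Cc2ccccc2)CO1 | starting material
21 | acryloyl chloride | C=CC(Cl)=O | starting material
22 | (S)-3-acryloyl-4-benzyl-1,3-oxazolidin-2-one | C=CC(=O)N1[C@@H](Cc2ccccc2)COC1=O | intermediate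
23 | (S)-4-benzyl-3-{[(1R,2S,5S)-4-(tert-butoxycarbonyl)-5-methyl-2-(prop-2-en-1-yl)cyclohex-3-en-1-yl]carbonyl}-1,3-oxazolidin-2-one | C=CC[C@H]1C=C(C(=O)OC(C)(C)C)[C@@H](C)C[C@H]1C(=O)N1[C@@H](Cc2ccccc2)COC1=O | intermediate
24 | (1R,2S,5S)-4-(tert-butoxycarbonyl)-5-methyl-2-(prop-2-en-1-yl)cyclohex-3-ene-1-carboxylic acid | C=CC[C@H]1C=C(C(=O)OC(C)(C)C)[C@@H](C)C[C@H]1C(=O)O | intermediate
25 | 1,3-dioxoisoindolin-2-yl ester of 24 (not isolated) | C=CC[C@H]1C=C(C(=O)OC(C)(C)C)[C@@H](C)C[C@H]1C(=O)ON1C(=O)c2ccccc2C1=O | intermediate
26 | coupled keto ester: ring A (C6 allyl, C12 methyl, C9 tert-butyl ester; C6, C12, C15 as in the target) bonded C15–C27 to the 2-(trimethylsilyl)ethyl 2-oxocyclohexanecarboxylate ring C; C27 trans to the C25 branch, C19 labile | C=CC[C@H]1C=C(C(=O)OC(C)(C)C)[C@@H](C)C[C@@H]1[C@H]2C[C@H]([C@H](C)C[C@H](C)C=C)CC(=O)[C@@H]2C(=O)OCC[Si](C)(C)C | intermediate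
27 | C19 phenylselanyl derivative of 26 (selenium cis to C27–H; not isolated) | C=CC[C@H]1C=C(C(=O)OC(C)(C)C)[C@@H](C)C[C@@H]1[C@H]2C[C@H]([C@H](C)C[C@H](C)C=C)CC(=O)[C@@]2([Se]c3ccccc3)C(=O)OCC[Si](C)(C)C | intermediate
28 | alkylidene β-keto ester: as 26 with a C27=C19 double bond | C=CC[C@H]1C=C(C(=O)OC(C)(C)C)[C@@H](C)C[C@@H]1C2=C(C(=O)OCC[Si](C)(C)C)C(=O)C[C@@H]([C@H](C)C[C@H](C)C=C)C2 | intermediate
29 | cis keto ester: C27 epimer of 26, with the C15 and C28 branches cis on ring C as in the target; C19 labile | C=CC[C@H]1C=C(C(=O)OC(C)(C)C)[C@@H](C)C[C@@H]1[C@@H]2C[C@H]([C@H](C)C[C@H](C)C=C)CC(=O)[C@@H]2C(=O)OCC[Si](C)(C)C | intermediate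
30 | macrocyclic keto ester: eleven-membered ring closed, C3=C4 alkene (E/Z mixture), C21 ketone, C19–H labile | C[C@@H]1C=CC[C@H]2C=C(C(=O)OC(C)(C)C)[C@@H](C)C[C@@H]2[C@@H]3C[C@H]([C@H](C)C1)CC(=O)[C@@H]3C(=O)OCC[Si](C)(C)C | intermediate
31 | saturated macrocyclic keto ester (C3–C4 single bond) | C[C@@H]1CCC[C@H]2C=C(C(=O)OC(C)(C)C)[C@@H](C)C[C@@H]2[C@@H]3C[C@H]([C@H](C)C1)CC(=O)[C@@H]3C(=O)OCC[Si](C)(C)C | intermediate
32 | C19-methyl keto ester: quaternary C19 with C20 trans and C17 ester cis to C15 | C[C@@H]1CCC[C@H]2C=C(C(=O)OC(C)(C)C)[C@@H](C)C[C@@H]2[C@@H]3C[C@H]([C@H](C)C1)CC(=O)[C@]3(C)C(=O)OCC[Si](C)(C)C | intermediate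
33 | C21 alcohol (hydroxyl cis to C17) | C[C@@H]1CCC[C@H]2C=C(C(=O)OC(C)(C)C)[C@@H](C)C[C@@H]2[C@@H]3C[C@H]([C@H](C)C1)C[C@H](O)[C@]3(C)C(=O)OCC[Si](C)(C)C | intermediate
34 | C21 acetate, 2-(trimethylsilyl)ethyl ester | C[C@@H]1CCC[C@H]2C=C(C(=O)OC(C)(C)C)[C@@H](C)C[C@@H]2[C@@H]3C[C@H]([C@H](C)C1)C[C@H](OC(C)=O)[C@]3(C)C(=O)OCC[Si](C)(C)C | intermediate
35 | seco acid: carbocyclic tricycle with C15–H, free C17 acid, C21 acetate, C9 tert-butyl ester; all carbon stereocentres as in the target | C[C@@H]1CCC[C@H]2C=C(C(=O)OC(C)(C)C)[C@@H](C)C[C@@H]2[C@@H]3C[C@H]([C@H](C)C1)C[C@H](OC(C)=O)[C@]3(C)C(=O)O | intermediate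
36 | C15-hydroxy acid (hydroxyl where C15–H stood; not isolated) | C[C@@H]1CCC[C@H]2C=C(C(=O)OC(C)(C)C)[C@@H](C)C[C@]2(O)[C@@H]3C[C@H]([C@H](C)C1)C[C@H](OC(C)=O)[C@]3(C)C(=O)O | intermediate
37 | spiro lactone acetate: ring B closed (O16–C15), C21 acetate, C9 tert-butyl ester | C[C@@H]1CCC[C@H]2C=C(C(=O)OC(C)(C)C)[C@@H](C)C[C@@]23OC(=O)[C@@]2(C)[C@@H](OC(C)=O)C[C@H](C[C@H]23)[C@H](C)C1 | intermediate
38 | hydroxy lactone (C21 alcohol) | C[C@@H]1CCC[C@H]2C=C(C(=O)OC(C)(C)C)[C@@H](C)C[C@@]23OC(=O)[C@@]2(C)[C@@H](O)C[C@H](C[C@H]23)[C@H](C)C1 | intermediate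
39 | keto lactone (C21 ketone, C23 methylene) | C[C@@H]1CCC[C@H]2C=C(C(=O)OC(C)(C)C)[C@@H](C)C[C@@]23OC(=O)[C@@]2(C)C(=O)C[C@H](C[C@H]23)[C@H](C)C1 | intermediate
40 | dione tert-butyl ester (C21 and C23 ketones) | C[C@@H]1CCC[C@H]2C=C(C(=O)OC(C)(C)C)[C@@H](C)C[C@@]23OC(=O)[C@@]2(C)C(=O)C(=O)[C@H](C[C@H]23)[C@H](C)C1 | intermediate
41 | CNP0115928.1 (2R,6S,12S,15R,19R,25R,27R,28R by the atom order of its SMILES) | C[C@@H]1CCC[C@H]2C=C(C(=O)O)[C@@H](C)C[C@@]23OC(=O)[C@@]2(C)C(=O)C(=O)[C@H](C[C@H]23)[C@H](C)C1 | target

**Count and risks**

Total: 28 steps. Longest linear sequence: 22 steps (steps 1–8, then 15–28). The ring A branch (steps 9–14) joins at step 15.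

The three steps most likely to fail:

Step 24. The oxidation may go to the wrong place: non-directed hydroxylation of the remote methines C2–H or C28–H, epoxidation at C7=C8, or poor binding of the crowded carboxylate. In that case O16–C15 is made by 1,5-hydrogen transfer to an amidyl radical, which is known chemistry (N-iodoamide photolysis of the Barton type under Suárez conditions). Setting out from 35, coupling with NH4Cl (EDC·HCl, HOBt, iPr2NEt, DMF) would give the primary amide F1. Irradiation with PhI(OAc)2 and I2 in CH2Cl2 generates the N-iodoamide, whose amidyl radical abstracts the C15 hydrogen through a six-membered transition state. The resulting tertiary C15 iodide is displaced by the amide oxygen on the only face the bridge leaves open, giving the iminolactone F2. Hydrolysis in aqueous AcOH–THF gives 37, where the route resumes at step 25.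

Step 18. Ring closure may lose to oligomerisation, because 29 must place both ring C branches axial before the chain ends can meet. In that case the ring is closed one stage earlier, while C27 is still trigonal, and the ring rather than the C25 branch then directs the hydride. Setting out from 28, the same ruthenium carbene at high dilution would give the macrocyclic alkylidene β-keto ester F3. The copper hydride reduction of step 17, now delivering hydride to C27 from the face outside the bridge, returns to the route at 30.

Step 27. SeO2 may over-oxidise (dehydrogenation toward C25, allylic attack on ring A), or the β-keto lactone may open in hot aqueous dioxane. In that case the second carbonyl is introduced in two mild steps. Setting out from 39, the potassium enolate (KHMDS, THF, −78 °C), which can form only toward C23, is hydroxylated with 2-(phenylsulfonyl)-3-phenyloxaziridine to the C23-hydroxy ketone F4 (either C23 epimer serves). Dess–Martin oxidation then gives 40, where the route resumes at step 28.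

**Further compounds**

F1 | step 24 | primary amide of seco acid 35 | C[C@@H]1CCC[C@H]2C=C(C(=O)OC(C)(C)C)[C@@H](C)C[C@@H]2[C@@H]3C[C@H]([C@H](C)C1)C[C@H](OC(C)=O)[C@]3(C)C(N)=O
F2 | step 24 | iminolactone (C17=NH analogue of 37) | C[C@@H]1CCC[C@H]2C=C(C(=O)OC(C)(C)C)[C@@H](C)C[C@@]23OC(=N)[C@@]2(C)[C@@H](OC(C)=O)C[C@H](C[C@H]23)[C@H](C)C1
F3 | step 18 | macrocyclic alkylidene β-keto ester (C3=C4 and C27=C19) | C[C@@H]1C=CC[C@H]2C=C(C(=O)OC(C)(C)C)[C@@H](C)C[C@@H]2C3=C(C(=O)OCC[Si](C)(C)C)C(=O)C[C@H](C3)[C@H](C)C1
F4 | step 27 | C23-hydroxy keto lactone (C23 epimers) | C[C@@H]1CCC[C@H]2C=C(C(=O)OC(C)(C)C)[C@@H](C)C[C@@]23OC(=O)[C@@]2(C)C(=O)C(O)[C@H](C[C@H]23)[C@H](C)C1
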